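**Plan**

1. Retrosynthetic cuts, in order: the three O–CH2Ph bonds (5-O, 7-O, 4'-O); C4–C4a of ring C; the O1–C2 aryl vinyl ether bond; C2–C3 and C1'–C2 on the ring B side; the C5–O and C8a–O bonds on the ring A side.
2. Enabling feature: C4a is the only hydrogen-bearing carbon of the pentaoxygenated ring A. It lies between C8a (which carries O1) and C5–O and is para to C7–O, so an acyl carbon C4 tethered through O1–C2–C3 can bond nowhere else on ring A.
3. Forward order: rings A and B are bought as benzenes. Ring A is taken to a monophenol (steps 1–5), ring B is extended by C2, C3 and C4 to a β-chloroacrylate (steps 6–10), and the two are joined at O1–C2 (step 11). Ring C, the only ring built, is closed at C4–C4a (step 13) before debenzylation (step 14).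
4. Stereochemistry: the target has no stereocentre. The racemic centres of the aldol stage are erased by oxidation and enol chlorination, and the enol ether geometry converges during ring closure.
5. Protecting groups: benzyl on the 5-, 7- and 4'-oxygens, removed together at the end. Benzylating the 5-oxygen as well gives a ring A phenol with a single hydroxyl, so the vinylation needs no statistical mono-functionalisation and no free phenol meets the anhydride in the ring closure.

Key step: step 13

Remark on the chemistry: the geometry of the tetrasubstituted chloroalkene (step 10) and enol ether (step 11) is not controlled. Both are written without geometry as E/Z mixtures. The acid and its mixed anhydride are drawn as the E isomer (carboxyl cis to aryloxy), which is the one that cyclises; the Z isomer is expected to converge on it in step 13.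

**Route**

Step 1
Reactants: 1 2,6-dimethoxyphenol
Product: 2 2-(benzyloxy)-1,3-dimethoxybenzene
Conditions: BnBr, K2CO3, DMF, 60 °C
Reagents that add atoms: benzyl bromide, BrCc1ccccc1
Why: Williamson ether synthesis on the phenoxide with a reactive benzylic halide; the benzyl ether marks the oxygen that becomes the free 7-OH.

Step 2
Reactants: 2 2-(benzyloxy)-1,3-dimethoxybenzene
Product: 4 3-(benzyloxy)-1,5-dibromo-2,4-dimethoxybenzene, via monobromide 3 (not isolated)
Conditions: NBS (2.1 equiv), MeCN, 0 °C → rt
Reagents that add atoms: N-bromosuccinimide, O=C1CCC(=O)N1Br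
Why: Electrophilic aromatic bromination in which each bromine enters ortho to one flanking methoxy group and para to the other, while the central benzyloxy group, twisted out of conjugation by its two neighbours, directs only weakly to the remaining carbon, as in the dibromination of 1,2,3-trialkoxybenzenes.

Step 3
Reactants: 4 3-(benzyloxy)-1,5-dibromo-2,4-dimethoxybenzene
Product: 7 3-(benzyloxy)-5-bromo-2,4-dimethoxyphenol, via aryllithium 5 (not isolated), via lithium arylborate 6 (not isolated)
Conditions: n-BuLi (1.0 equiv), THF, −78 °C; B(OMe)3, −78 → 0 °C; then AcOH, 30% aq. H2O2, 0 °C → rt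
Reagents that add atoms: hydrogen peroxide, OO
Why: One equivalent of n-BuLi should effect a single bromine–lithium exchange on the symmetric dibromide (the aryllithium is not exchanged again), and borate formation followed by peroxide oxidation with 1,2-shift of the aryl group from boron to oxygen is the standard lithiation–borylation–oxidation route from an aryl bromide to a phenol.

Step 4
Reactants: 7 3-(benzyloxy)-5-bromo-2,4-dimethoxyphenol
Product: 8 1,3-bis(benzyloxy)-5-bromo-2,4-dimethoxybenzene
Conditions: BnBr, K2CO3, DMF, 60 °C
Reagents that add atoms: benzyl bromide, BrCc1ccccc1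
Why: Williamson ether synthesis; this benzyl ether becomes the 5-O protecting group and is installed now so that the two ring A oxygens introduced from the bromides are told apart.

Step 5
Reactants: 8 1,3-bis(benzyloxy)-5-bromo-2,4-dimethoxybenzene
Product: 11 3,5-bis(benzyloxy)-2,4-dimethoxyphenol, via aryllithium 9 (not isolated), via lithium arylborate 10 (not isolated)
Conditions: n-BuLi (1.05 equiv), THF, −78 °C; B(OMe)3, −78 → 0 °C; then AcOH, 30% aq. H2O2, 0 °C → rt
Reagents that add atoms: hydrogen peroxide, OO
Why: The same lithiation–borylation–oxidation sequence on the remaining bromide; the lithiated carbon lies next to a methoxy group and not next to a benzyloxy group, so benzylic deprotonation and Wittig rearrangement are not expected at −78 °C.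

Step 6
Reactants: 12 2,5-dimethoxyphenol
Product: 13 2-(benzyloxy)-1,4-dimethoxybenzene
Conditions: BnBr, K2CO3, DMF, 60 °C
Reagents that add atoms: benzyl bromide, BrCc1ccccc1
Why: Williamson ether synthesis; the benzyl ether marks the future 4'-OH and, as a para-directing group, fixes the site of the following formylation.

Step 7
Reactants: 13 2-(benzyloxy)-1,4-dimethoxybenzene
Product: 15 4-(benzyloxy)-2,5-dimethoxybenzaldehyde, via iminium salt 14 (not isolated)
Conditions: POCl3, DMF, 0 → 70 °C; then H2O
Reagents that add atoms: N,N-dimethylformamide, CN(C)C=O; water, O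
Why: Vilsmeier–Haack formylation of a 1,2,4-trialkoxybenzene, which occurs at the carbon para to the benzyloxy group and ortho to a methoxy group (the pattern known from 1,2,4-trimethoxybenzene), since the carbon between two alkoxy groups is hindered and the third free carbon has no para donor.

Step 8
Reactants: 15 4-(benzyloxy)-2,5-dimethoxybenzaldehyde; 16 methyl methoxyacetate
Product: 18 methyl 3-[4-(benzyloxy)-2,5-dimethoxyphenyl]-3-hydroxy-2-methoxypropanoate (racemic syn/anti mixture), via lithium enolate 17 (not isolated)
Conditions: LiN(i-Pr)2, THF, −78 °C, 16; then 15, −78 °C; AcOH quench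
Reagents that add atoms: none
Why: Aldol addition of the lithium enolate of a glycolate ester to an aromatic aldehyde forms C2–C3; the two stereocentres arise without control, which does not matter because one is oxidised away in step 9 and the other is lost in step 10.

Step 9
Reactants: 18 methyl 3-[4-(benzyloxy)-2,5-dimethoxyphenyl]-3-hydroxy-2-methoxypropanoate
Product: 19 methyl 3-[4-(benzyloxy)-2,5-dimethoxyphenyl]-2-methoxy-3-oxopropanoate (racemic)
Conditions: Dess–Martin periodinane, CH2Cl2, rt
Reagents that add atoms: none
Why: Dess–Martin oxidation of a secondary benzylic alcohol to the aryl ketone under neutral conditions that avoid retro-aldol cleavage and leave the benzyl ether and the electron-rich ring untouched.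

Step 10
Reactants: 19 methyl 3-[4-(benzyloxy)-2,5-dimethoxyphenyl]-2-methoxy-3-oxopropanoate
Product: 20 methyl 3-[4-(benzyloxy)-2,5-dimethoxyphenyl]-3-chloro-2-methoxyprop-2-enoate (E/Z mixture)
Conditions: (COCl)2, DMF, CH2Cl2, 0 °C → rt
Reagents that add atoms: oxalyl chloride, O=C(Cl)C(=O)Cl
Why: Vilsmeier-type deoxychlorination of a 1,3-dicarbonyl compound, in which the enol oxygen of the β-keto ester attacks the chloroiminium salt and chloride then replaces the formamide leaving group at the aryl-stabilised carbon C2 of the future flavone by addition–elimination.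

Step 11
Reactants: 20 methyl 3-[4-(benzyloxy)-2,5-dimethoxyphenyl]-3-chloro-2-methoxyprop-2-enoate; 11 3,5-bis(benzyloxy)-2,4-dimethoxyphenol
Product: 21 methyl 3-[3,5-bis(benzyloxy)-2,4-dimethoxyphenoxy]-3-[4-(benzyloxy)-2,5-dimethoxyphenyl]-2-methoxyprop-2-enoate (E/Z mixture)
Conditions: Cs2CO3, DMF, 70 °C, argon
Reagents that add atoms: none
Why: Nucleophilic vinylic substitution by addition–elimination, in which the caesium phenoxide adds to the chlorine-bearing carbon and the ester-stabilised carbanion expels chloride, as in the classical preparation of 3-aryloxyacrylates from β-chlorocinnamates and β-chlorocrotonates; the polar aprotic medium favours O- over C-attack and phenol 11 offers a single hydroxyl.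

Step 12
Reactants: 21 methyl 3-[3,5-bis(benzyloxy)-2,4-dimethoxyphenoxy]-3-[4-(benzyloxy)-2,5-dimethoxyphenyl]-2-methoxyprop-2-enoate
Product: 22 (E)-3-[3,5-bis(benzyloxy)-2,4-dimethoxyphenoxy]-3-[4-(benzyloxy)-2,5-dimethoxyphenyl]-2-methoxyprop-2-enoic acid (drawn isomer of an E/Z mixture)
Conditions: LiOH, THF/MeOH/H2O, 45 °C; then 1 M HCl, 0 °C
Reagents that add atoms: lithium hydroxide, [Li+].[OH-]
Why: Saponification by acyl–oxygen cleavage; the push–pull enol ether is a poor Michael acceptor, so hydroxide should attack the ester carbonyl and not the aryloxy-bearing carbon, as in the hydrolysis of 3-aryloxycinnamates.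

Step 13
Reactants: 22 (E)-3-[3,5-bis(benzyloxy)-2,4-dimethoxyphenoxy]-3-[4-(benzyloxy)-2,5-dimethoxyphenyl]-2-methoxyprop-2-enoic acid
Product: 24 5,7-bis(benzyloxy)-2-[4-(benzyloxy)-2,5-dimethoxyphenyl]-3,6,8-trimethoxy-4H-chromen-4-one, via mixed anhydride 23 (not isolated)
Conditions: TFAA (2 equiv), CH2Cl2, 0 °C → rt; aq. NaHCO3 work-up
Reagents that add atoms: none
Why: Trifluoroacetic anhydride converts the acid into mixed anhydride 23, whose acyl group is attacked by C4a of ring A, and loss of the C4a proton restores the aromatic ring and leaves the C4 ketone, so the C4–C4a bond and ring C form in one operation. The closest known reaction is the intramolecular Friedel–Crafts acylation of 3-aryloxyacrylic and 3-aryloxycinnamic acids to chromones and flavones. Ring C closes in a 6-exo-trig mode, the arene carbon adding to the anhydride carbonyl whose oxygen stays outside the ring (6-exo-dig if the free acylium ion is involved). No stereocentre is formed, and the enol ether geometry should converge because the activated acyl species is a ketene–oxocarbenium hybrid with a low barrier to rotation about C2–C3 and because trifluoroacetic acid can protonate C3 reversibly. The step needs site selectivity for ring A over ring B and over intermolecular trifluoroacetylation: C4a is the only C–H of ring A, is ortho to O1 and to the 5-benzyloxy group and para to the 7-benzyloxy group, and closes a six-membered aromatic pyranone, whereas attack on C6' of ring B would give a strained indenone at a carbon activated by a single methoxy group. Without a Lewis acid and at 0 °C to room temperature the three benzyl ethers and the aryl vinyl ether should survive.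

Step 14
Reactants: 24 5,7-bis(benzyloxy)-2-[4-(benzyloxy)-2,5-dimethoxyphenyl]-3,6,8-trimethoxy-4H-chromen-4-one
Product: 25 5,7,4'-trihydroxy-3,6,8,2',5'-pentamethoxyflavone
Conditions: H2 (1 atm), 10% Pd/C, EtOAc/MeOH, rt
Reagents that add atoms: none
Why: Catalytic hydrogenolysis of the three aryl benzyl ethers; the tetrasubstituted C2–C3 double bond of the pyranone, the ketone and the five methyl ethers are inert under these conditions, so the 5-, 7- and 4'-hydroxyls are freed together.

**Compound list**

1 | 2,6-dimethoxyphenol | COc1cccc(OC)c1O | starting material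
2 | 2-(benzyloxy)-1,3-dimethoxybenzene | COc1cccc(OC)c1OCc1ccccc1 | intermediate
3 | 2-(benzyloxy)-4-bromo-1,3-dimethoxybenzene (monobromide, not isolated) | COc1ccc(Br)c(OC)c1OCc1ccccc1 | intermediate
4 | 3-(benzyloxy)-1,5-dibromo-2,4-dimethoxybenzene | COc1c(Br)cc(Br)c(OC)c1OCc1ccccc1 | intermediate
5 | [3-(benzyloxy)-5-bromo-2,4-dimethoxyphenyl]lithium (not isolated) | [Li]c1cc(Br)c(OC)c(OCc2ccccc2)c1OC | intermediate
6 | lithium [3-(benzyloxy)-5-bromo-2,4-dimethoxyphenyl]trimethoxyborate (not isolated) | [Li+].CO[B-](OC)(OC)c1cc(Br)c(OC)c(OCc2ccccc2)c1OC | intermediate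
7 | 3-(benzyloxy)-5-bromo-2,4-dimethoxyphenol | COc1c(O)cc(Br)c(OC)c1OCc1ccccc1 | intermediate
8 | 1,3-bis(benzyloxy)-5-bromo-2,4-dimethoxybenzene | COc1c(OCc2ccccc2)cc(Br)c(OC)c1OCc1ccccc1 | intermediate
9 | [3,5-bis(benzyloxy)-2,4-dimethoxyphenyl]lithium (not isolated) | [Li]c1cc(OCc2ccccc2)c(OC)c(OCc2ccccc2)c1OC | intermediate
10 | lithium [3,5-bis(benzyloxy)-2,4-dimethoxyphenyl]trimethoxyborate (not isolated) | [Li+].CO[B-](OC)(OC)c1cc(OCc2ccccc2)c(OC)c(OCc2ccccc2)c1OC | intermediate
11 | 3,5-bis(benzyloxy)-2,4-dimethoxyphenol | COc1c(O)cc(OCc2ccccc2)c(OC)c1OCc1ccccc1 | intermediate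
12 | 2,5-dimethoxyphenol | COc1ccc(OC)c(O)c1 | starting material
13 | 2-(benzyloxy)-1,4-dimethoxybenzene | COc1ccc(OC)c(OCc2ccccc2)c1 | intermediate
14 | N-[4-(benzyloxy)-2,5-dimethoxybenzylidene]-N-methylmethanaminium chloride (not isolated) | C[N+](C)=Cc1cc(OC)c(OCc2ccccc2)cc1OC.[Cl-] | intermediate
15 | 4-(benzyloxy)-2,5-dimethoxybenzaldehyde | COc1cc(C=O)c(OC)cc1OCc1ccccc1 | intermediate
16 | methyl methoxyacetate | COCC(=O)OC | starting material
17 | lithium enolate of methyl methoxyacetate (not isolated) | [Li+].[O-]C(OC)=COC | intermediate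
18 | methyl 3-[4-(benzyloxy)-2,5-dimethoxyphenyl]-3-hydroxy-2-methoxypropanoate (racemic syn/anti mixture) | COC(C(=O)OC)C(O)c1cc(OC)c(OCc2ccccc2)cc1OC | intermediate
19 | methyl 3-[4-(benzyloxy)-2,5-dimethoxyphenyl]-2-methoxy-3-oxopropanoate (racemic) | COC(C(=O)OC)C(=O)c1cc(OC)c(OCc2ccccc2)cc1OC | intermediate
20 | methyl 3-[4-(benzyloxy)-2,5-dimethoxyphenyl]-3-chloro-2-methoxyprop-2-enoate (E/Z mixture) | COC(=O)C(OC)=C(Cl)c1cc(OC)c(OCc2ccccc2)cc1OC | intermediate
21 | methyl 3-[3,5-bis(benzyloxy)-2,4-dimethoxyphenoxy]-3-[4-(benzyloxy)-2,5-dimethoxyphenyl]-2-methoxyprop-2-enoate (E/Z mixture) | COC(=O)C(OC)=C(Oc1cc(OCc2ccccc2)c(OC)c(OCc2ccccc2)c1OC)c1cc(OC)c(OCc2ccccc2)cc1OC | intermediate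
22 | (E)-3-[3,5-bis(benzyloxy)-2,4-dimethoxyphenoxy]-3-[4-(benzyloxy)-2,5-dimethoxyphenyl]-2-methoxyprop-2-enoic acid (carboxyl cis to aryloxy; drawn isomer of an E/Z mixture) | OC(=O)/C(OC)=C(\Oc1cc(OCc2ccccc2)c(OC)c(OCc2ccccc2)c1OC)c1cc(OC)c(OCc2ccccc2)cc1OC | intermediate
23 | mixed anhydride of acid 22 and trifluoroacetic acid (not isolated) | O=C(OC(=O)/C(OC)=C(\Oc1cc(OCc2ccccc2)c(OC)c(OCc2ccccc2)c1OC)c1cc(OC)c(OCc2ccccc2)cc1OC)C(F)(F)F | intermediate
24 | 5,7-bis(benzyloxy)-2-[4-(benzyloxy)-2,5-dimethoxyphenyl]-3,6,8-trimethoxy-4H-chromen-4-one | COc1cc(-c2oc3c(OC)c(OCc4ccccc4)c(OC)c(OCc4ccccc4)c3c(=O)c2OC)c(OC)cc1OCc1ccccc1 | intermediate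
25 | 5,7,4'-trihydroxy-3,6,8,2',5'-pentamethoxyflavone [5,7-dihydroxy-2-(4-hydroxy-2,5-dimethoxyphenyl)-3,6,8-trimethoxy-4H-chromen-4-one] | COc1cc(-c2oc3c(OC)c(O)c(OC)c(O)c3c(=O)c2OC)c(OC)cc1O | target

**Count**

Total steps: 14. Longest linear sequence: 9 steps (12 → 25 through steps 6–14; the ring A branch 1 → 25 through steps 1–5 and 11–14 is equally long).

**Steps most likely to fail**

Step 11. The phenoxide may add too slowly to a tetrasubstituted carbon that is deactivated by the α-methoxy group and the electron-rich ring B. Demethylation of the methyl ester by the phenoxide, attack through the ring carbon of the phenoxide, or oxidative decay of the electron-rich phenoxide could then take over. The fallback sets out from β-keto ester 19 and phenol 11 and returns at ester 21; it also bypasses step 10. Compound 19 is deprotonated with KN(SiMe3)2 in THF at −78 °C and the enolate is O-sulfonylated with N-phenylbis(trifluoromethanesulfonimide) to give methyl 3-[4-(benzyloxy)-2,5-dimethoxyphenyl]-2-methoxy-3-[(trifluoromethanesulfonyl)oxy]prop-2-enoate F1. F1 and 11 are then joined by palladium-catalysed C–O cross-coupling (Pd2(dba)3, 2-di-tert-butylphosphino-2',4',6'-triisopropylbiphenyl, K3PO4, toluene, 80 °C). Zerovalent palladium inserts into the C–OTf bond and the aryl vinyl ether is released by reductive elimination, so bond formation no longer depends on the electrophilicity of the alkene.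

Step 13. The activated acid may react elsewhere before ring C closes. The possibilities are trifluoroacetylation of ring A by excess anhydride, closure of the geometric isomer with the acyl group cis to ring B onto C6', and acid-induced loss of a benzyl group. The fallback sets out from ester 21 and returns at flavone 24, forming the same C4–C4a bond with reversed polarity and without acid. NBS in MeCN at 0 °C should brominate the only ring A C–H to give methyl (E)-3-[3,5-bis(benzyloxy)-2-bromo-4,6-dimethoxyphenoxy]-3-[4-(benzyloxy)-2,5-dimethoxyphenyl]-2-methoxyprop-2-enoate F2. The E isomer is used; the Z isomer would be separated and re-equilibrated by heating with a trace of acid. Bromine–lithium exchange with n-BuLi in THF at −100 °C gives the aryllithium F3, which adds to the neighbouring ester carbonyl and expels methoxide (Parham cyclisation) to give 24.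

Step 3. Control over the single bromine–lithium exchange may be lost. Proton transfer from the acidic C–H between the two bromines, double exchange, or butylation of the aryllithium by the 1-bromobutane formed would lead to mixtures of debrominated and doubly hydroxylated material. The fallback sets out from dibromide 4 and returns at phenol 11, bypassing steps 3 to 5 and using no organolithium. Double Miyaura borylation (B2pin2, Pd(dppf)Cl2, KOAc, dioxane, 90 °C) gives 2,2'-[5-(benzyloxy)-4,6-dimethoxy-1,3-phenylene]bis(4,4,5,5-tetramethyl-1,3,2-dioxaborolane) F4. Oxidation with H2O2/NaOH gives the symmetric 5-(benzyloxy)-4,6-dimethoxybenzene-1,3-diol F5. Monobenzylation with one equivalent of BnBr and K2CO3 then gives 11. The two hydroxyls are equivalent, so only one mono-ether can form; diol and bis-ether would be separated and the diol recycled.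

**Further compounds**

F1 | step 11 | methyl 3-[4-(benzyloxy)-2,5-dimethoxyphenyl]-2-methoxy-3-[(trifluoromethanesulfonyl)oxy]prop-2-enoate (E/Z mixture) | COC(=O)C(OC)=C(OS(=O)(=O)C(F)(F)F)c1cc(OC)c(OCc2ccccc2)cc1OC
F2 | step 13 | methyl (E)-3-[3,5-bis(benzyloxy)-2-bromo-4,6-dimethoxyphenoxy]-3-[4-(benzyloxy)-2,5-dimethoxyphenyl]-2-methoxyprop-2-enoate | COC(=O)/C(OC)=C(\Oc1c(Br)c(OCc2ccccc2)c(OC)c(OCc2ccccc2)c1OC)c1cc(OC)c(OCc2ccccc2)cc1OC
F3 | step 13 | aryllithium formed from F2 by bromine–lithium exchange | COC(=O)/C(OC)=C(\Oc1c([Li])c(OCc2ccccc2)c(OC)c(OCc2ccccc2)c1OC)c1cc(OC)c(OCc2ccccc2)cc1OC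
F4 | step 3 | 2,2'-[5-(benzyloxy)-4,6-dimethoxy-1,3-phenylene]bis(4,4,5,5-tetramethyl-1,3,2-dioxaborolane) | COc1c(B2OC(C)(C)C(C)(C)O2)cc(B2OC(C)(C)C(C)(C)O2)c(OC)c1OCc1ccccc1
F5 | step 3 | 5-(benzyloxy)-4,6-dimethoxybenzene-1,3-diol | COc1c(O)cc(O)c(OC)c1OCc1ccccc1
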